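**Strategy.** In ring A (carotenoid numbering C1–C6, ester oxygen on C3, methyl C18 on C5) the C3 carbinol lies β to C5, and C5=C6 becomes an enal double bond once C7 is a formyl carbon: a double aldol retron. Cutting C3–C4 and C5=C6 leaves acetone (C4, C5, C18) and the symmetric 3,3-dimethylpentanedial (C7, C6, C1, C2, C3). One pot joins them: an L-proline aldol sets C3, and an ammonium-salt aldol condensation closes ring A to (3R)-3-hydroxy-β-cyclocitral. Reduction, phosphonium salt formation, Wittig reaction with β-apo-8'-carotenal and acylation with oleoyl chloride complete the ester.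

Key step: step 2

Assumption: 3,3-dimethylpentane-1,5-diol, all-E β-apo-8'-carotenal and oleoyl chloride are taken as catalogue compounds; the diol is otherwise one LiAlH4 reduction away from 3,3-dimethylglutaric anhydride.

**Step 1**
Reactants: 1 3,3-dimethylpentane-1,5-diol
Product: 2 3,3-dimethylpentanedial
Conditions: (COCl)2, DMSO, CH2Cl2, −78 °C; Et3N, −78 → 0 °C; used crude
Reagents that add atoms: none
Why: Swern oxidation should take both primary alcohols to the aldehyde stage without over-oxidation, and the cold, non-aqueous, weakly basic medium should keep the dialdehyde from hydrating or self-condensing before use.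

**Step 2**
Reactants: 2 3,3-dimethylpentanedial; 3 acetone (excess, co-solvent)
Product: 7 (4R)-4-hydroxy-2,6,6-trimethylcyclohex-1-ene-1-carbaldehyde, via open-chain aldol 4 (not isolated), via δ-lactol 5 (not isolated), via ring carbinol 6 (not isolated)
Conditions: L-proline (20 mol %), acetone/CHCl3 1:4, rt; then acetone stripped in vacuo, THF, [Bn2NH2][O2CCF3] (20 mol %), rt, same flask
Reagents that add atoms: none
Why: L-Proline turns acetone into its enamine, which should add through the hydrogen-bonded chair-like transition state to the Re face of one of the two homotopic formyl groups of 2, making the C3–C4 bond and the carbinol centre of 4 under catalyst control (it becomes the 3R centre); 4 rests as δ-lactol 5, which shields the second formyl group from a second intermolecular aldol. The dibenzylammonium salt then converts the formyl group released from 5 into its enamine, whose α-carbon C6 adds to the C5 ketone in a 6-(enolexo)-exo-trig closure to ring carbinol 6, and loss of water from the β-hydroxy iminium ion gives the tetrasubstituted C5=C6 bond conjugated with C7=O. The closest known reaction type is the proline-catalysed aldol of acetone with α-unbranched aldehydes, followed in the same pot by a secondary-ammonium-catalysed aldol condensation to a cycloalkene carbaldehyde, as known for 1,4-dialdehydes. The step needs the aldehyde α-carbon C6, not the ketone α-carbon C4, to be the donor in the ring closure; enamine catalysis by a secondary ammonium salt should secure this because only the aldehyde condenses readily with the amine, and dehydration to the conjugated enal is the irreversible exit. It also needs the C3 hydroxyl to survive, hence the near-neutral medium at room temperature, since stronger acid, base or heat would eliminate water towards the cyclohexadiene aldehyde. The gem-dimethyl group at C1 should help the closure (gem-dialkyl effect) and leaves no enolisable position between the two arms.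

**Step 3**
Reactants: 7 (4R)-4-hydroxy-2,6,6-trimethylcyclohex-1-ene-1-carbaldehyde
Product: 8 (1R)-4-(hydroxymethyl)-3,5,5-trimethylcyclohex-3-en-1-ol
Conditions: NaBH4, CeCl3·7H2O, MeOH, 0 °C
Reagents that add atoms: none
Why: Luche reduction should deliver hydride 1,2 to the hindered conjugated aldehyde and leave the tetrasubstituted alkene and the carbinol centre untouched.

**Step 4**
Reactants: 8 (1R)-4-(hydroxymethyl)-3,5,5-trimethylcyclohex-3-en-1-ol
Product: 9 {[(4R)-4-hydroxy-2,6,6-trimethylcyclohex-1-en-1-yl]methyl}(triphenyl)phosphonium bromide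
Conditions: PPh3·HBr, MeOH, rt, dark; recrystallisation
Reagents that add atoms: triphenylphosphine hydrobromide, [Br-].c1ccc(cc1)[PH+](c1ccccc1)c1ccccc1
Why: Under HBr the primary allylic alcohol should ionise to the allyl cation, which PPh3 captures at the unhindered CH2 terminus (SN1-type phosphonium salt formation, as used for cyclogeranyl and C15 carotenoid salts), while the non-allylic C3 alcohol does not ionise, and recrystallisation of the salt should allow enantiomeric enrichment.

**Step 5**
Reactants: 9 the phosphonium bromide; 10 all-E β-apo-8'-carotenal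
Product: 11 (3R)-β,β-caroten-3-ol [(3R)-β-cryptoxanthin, all-E]
Conditions: NaOMe, MeOH/CH2Cl2, 0 °C → rt, Ar, dark; then heptane, reflux (Z→E equilibration), crystallisation
Reagents that add atoms: none
Why: Wittig reaction of the allylic ylide with the unhindered polyene aldehyde should form C7=C8 (the ring-methyl phosphonium plus polyene aldehyde pairing known from C10 + C20 + C10 carotenoid assembly), the free hydroxyl being tolerated and the crowded 7Z isomer being converged to the all-E polyene by thermal equilibration.

**Step 6**
Reactants: 11 (3R)-β-cryptoxanthin; 12 oleoyl chloride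
Product: 13 (3R)-β,β-caroten-3-yl (9Z)-octadec-9-enoate (CNP0152321.1)
Conditions: pyridine, DMAP (cat.), CH2Cl2, 0 °C → rt, Ar, dark
Reagents that add atoms: none
Why: Acylation of the unhindered secondary alcohol by the acid chloride under nucleophilic catalysis occurs at oxygen and so retains the 3R configuration, and the mild non-acidic conditions should leave the polyene and the Z alkene of the acyl chain untouched.

**Compound list**
1 | 3,3-dimethylpentane-1,5-diol | OCCC(C)(C)CCO | starting material
2 | 3,3-dimethylpentanedial | O=CCC(C)(C)CC=O | intermediate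
3 | acetone | CC(C)=O | starting material
4 | (5S)-5-hydroxy-3,3-dimethyl-7-oxooctanal (open-chain aldol) | CC(=O)C[C@@H](O)CC(C)(C)CC=O | intermediate
5 | 1-[(2S)-6-hydroxy-4,4-dimethyloxan-2-yl]propan-2-one (δ-lactol, anomer mixture) | CC(=O)C[C@@H]1CC(C)(C)CC(O)O1 | intermediate
6 | (4S)-2,4-dihydroxy-2,6,6-trimethylcyclohexane-1-carbaldehyde (ring carbinol, mixture at C1 and C2) | O[C@@H]1CC(C)(O)C(C=O)C(C)(C)C1 | intermediate
7 | (4R)-4-hydroxy-2,6,6-trimethylcyclohex-1-ene-1-carbaldehyde [(3R)-3-hydroxy-β-cyclocitral] | O[C@@H]1CC(C)=C(C=O)C(C)(C)C1 | intermediate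
8 | (1R)-4-(hydroxymethyl)-3,5,5-trimethylcyclohex-3-en-1-ol | O[C@@H]1CC(C)=C(CO)C(C)(C)C1 | intermediate
9 | {[(4R)-4-hydroxy-2,6,6-trimethylcyclohex-1-en-1-yl]methyl}(triphenyl)phosphonium bromide | O[C@@H]1CC(C)=C(C[P+](c2ccccc2)(c2ccccc2)c2ccccc2)C(C)(C)C1.[Br-] | intermediate
10 | all-E β-apo-8'-carotenal [(2E,4E,6E,8E,10E,12E,14E,16E)-2,6,11,15-tetramethyl-17-(2,6,6-trimethylcyclohex-1-en-1-yl)heptadeca-2,4,6,8,10,12,14,16-octaenal] | O=C/C(C)=C/C=C/C(C)=C/C=C/C=C(C)/C=C/C=C(C)/C=C/C1=C(C)CCCC1(C)C | starting material
11 | (3R)-β,β-caroten-3-ol [(3R)-β-cryptoxanthin, all-E] | O[C@@H]1CC(C)=C(/C=C/C(C)=C/C=C/C(C)=C/C=C/C=C(C)/C=C/C=C(C)/C=C/C2=C(C)CCCC2(C)C)C(C)(C)C1 | intermediate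
12 | oleoyl chloride [(9Z)-octadec-9-enoyl chloride] | CCCCCCCC/C=C\CCCCCCCC(Cl)=O | starting material
13 | (3R)-β,β-caroten-3-yl (9Z)-octadec-9-enoate | CCCCCCCC/C=C\CCCCCCCC(=O)O[C@@H]1CC(C)=C(/C=C/C(C)=C/C=C/C(C)=C/C=C/C=C(C)/C=C/C=C(C)/C=C/C2=C(C)CCCC2(C)C)C(C)(C)C1 | target

**Totals.** Total step count: 6. Longest linear sequence: 6 steps (1 → 2 → 7 → 8 → 9 → 11 → 13).

**Steps most likely to fail**

1. Step 2. The intermolecular aldol of an α-unbranched aldehyde may suffer from self-condensation of the dialdehyde, early loss of water and only moderate facial selectivity; the ring closure may be slowed by crowding at C6 next to the quaternary C1. The fallback sets out from 2 and replaces the enamine aldol by a reagent-controlled allylboration. Asymmetric methallylboration of one formyl group with (+)-B-(2-methylallyl)diisopinocampheylborane (from (+)-Ipc2BOMe and 2-methylallylmagnesium chloride; Et2O, −78 °C; ethanolamine work-up; Re-face delivery expected) should give (5R)-5-hydroxy-3,3,7-trimethyloct-7-enal F1. Ozonolysis of its 1,1-disubstituted alkene (O3, CH2Cl2, −78 °C; Me2S) should give the methyl ketone, which is δ-lactol 5, now isolated and purified. A separate closure with [Bn2NH2][O2CCF3] in THF then comes back to the route at 7.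

2. Step 5. The ylide sits next to two fully substituted ring carbons, so slow addition, ylide decay and Z isomers at the new double bond are the likely problems. The fallback swaps the roles of the partners and sets out from 10 and 7. Reduction of 10 (NaBH4, MeOH/THF, 0 °C) should give β-apo-8'-carotenol F2; PPh3·HBr in MeOH/CH2Cl2 should give (β-apo-8'-carotenyl)triphenylphosphonium bromide F3. Its unhindered polyenyl ylide (NaOMe, or 1,2-epoxybutane in EtOH at reflux) is then condensed with aldehyde 7, followed by the same thermal equilibration, and the route is rejoined at 11.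

3. Step 4. Ionisation under HBr may be accompanied by elimination from the allyl cation to dienes or by acid-promoted loss of the C3 hydroxyl. The fallback avoids the cation and sets out from 8. Corey–Kim bromination (NBS, Me2S, CH2Cl2, −20 → 0 °C), which is selective for the allylic primary alcohol, should give (1R)-4-(bromomethyl)-3,5,5-trimethylcyclohex-3-en-1-ol F4. SN2 displacement with PPh3 (toluene, rt) then comes back to the route at 9.

**Further compounds**
F1 | step 2 | (5R)-5-hydroxy-3,3,7-trimethyloct-7-enal | C=C(C)C[C@@H](O)CC(C)(C)CC=O
F2 | step 5 | β-apo-8'-carotenol [(2E,4E,6E,8E,10E,12E,14E,16E)-2,6,11,15-tetramethyl-17-(2,6,6-trimethylcyclohex-1-en-1-yl)heptadeca-2,4,6,8,10,12,14,16-octaen-1-ol] | OC/C(C)=C/C=C/C(C)=C/C=C/C=C(C)/C=C/C=C(C)/C=C/C1=C(C)CCCC1(C)C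
F3 | step 5 | (β-apo-8'-carotenyl)triphenylphosphonium bromide | [Br-].c1ccc(cc1)[P+](c1ccccc1)(c1ccccc1)C/C(C)=C/C=C/C(C)=C/C=C/C=C(C)/C=C/C=C(C)/C=C/C1=C(C)CCCC1(C)C
F4 | step 4 | (1R)-4-(bromomethyl)-3,5,5-trimethylcyclohex-3-en-1-ol | O[C@@H]1CC(C)=C(CBr)C(C)(C)C1
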